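At early times in oak and elm Z climbs at once while X lags, so Z comes first and the ratio X/Z starts small.

| flask | D | E | remark | time |
|---|---|---|---|---|
| oak | 0.72 M | 1.4 M | run made earlier |  |
| elm | 1.4 M | 2.16 M | run made earlier |  |
| flask | 0.72 M | 2.16 M |  | 3.0 h |

- oak (time / h: X / %, Z / %): 0.200: 0.9, 8.0; 0.667: 23.1, 26.0; 1.00: 42.6, 26.5; 1.50: 57.7, 23.6; 2.50: 69.2, 18.9
- elm (time / h: X / %, Z / %): 0.500: 15.2, 26.7; 1.00: 44.2, 27.5; 1.33: 56.5, 25.6; 2.00: 66.9, 22.6; 2.50: 70.4, 19.8

(standard deviation of a reading: 1 percentage point)

* ratio of X to Z at 4.0 min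
* ratio of X to Z at 30 min
* ratio of X to Z at 3.0 h
* which of X and Z there is more of at 3.0 h



So the early ratio grows, but how far does it go? At the last readings X/Z stands at 3.66 in oak and 3.56 in elm, and it is still climbing, so I can't stop there. But in oak and elm the gain of X per hour, taken per unit of Z, shrinks as the ratio grows. I assume that it falls along a straight line against X/Z, as it would if Z and X turned into each other, and I draw that line through the last two intervals of each run. Oak's line reaches zero gain at an X/Z of 3.79, and elm's at 3.95. Their mean, 3.87, is my closing ratio: the X/Z at which X stops gaining, an equilibrium constant if that assumption holds. It is a reading with the scatter of the runs, and I commit to it for the flask at 3.0 h.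

The forecast gives 0.025, 0.8 and 4.8, with X ahead. Its last value is higher than mine, on the grounds “or about 5 if the flask runs faster”.

The flask gives 0.0547, 0.640 and 3.67, with X ahead, 70.6 % against 19.2 % for Z.

    D + E → J (k = 0.0510 M⁻¹ min⁻¹)
    D + E ⇌ L (K = 0.110 M⁻¹, k = 1.10 M⁻¹ min⁻¹)
    J → Q (k = 0.0790 min⁻¹)
    Q ⇌ Z (K = 1.90, k = 0.250 min⁻¹)
    Z ⇌ X (K = 3.70, k = 0.0490 min⁻¹)

In the flask, the half-life of Z by the forward step to X alone, 0.24 h, is far shorter than the 3.0 h of the run. Reading at that time and not ten times later makes no difference, and the flask's ratio lies a little under my closing ratio.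

In the neighbour with 0.54 M of E, my closing ratio again gives 3.87 for X/Z. The computed ratio in that neighbour at 3.0 h is 3.36, with X at 47.7 %, Z at 14.2 % and 29.5 % of D still there.

The numbers in the tables are calculated for an exercise, noise included.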